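**Retrosynthetic overview**
1. The 14-membered ring is closed last by a ring contraction: a 15-membered thiolactone loses sulfur (ketone enolate → thiirane → phosphine), which forges the CH2–C(=O) bond of the 1,3-diketone. The thiolactone comes from intramolecular S-alkylation of a thiocarboxylate by a chloromethyl ketone.
2. The trans-decalin (rings A and B, four stereocentres) is made in one event by an enantioselective intramolecular Diels–Alder reaction of an open-chain chloromethyl trienone.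
3. The polyene is joined at the central bond of its E,E-diene by Negishi coupling of an E-vinyl iodide (Z,Z-dienyl carbinol half) with a skipped enyne (tether half); the enone is added by Wittig reaction.
4. Vinyl iodide: Roche ester + (R)-but-3-yn-2-ol by alkyne homologation, oxidative diyne coupling, zinc semi-reduction and Takai olefination. Enyne: hydroxyacetone by Z-selective Wittig reaction, bromination and copper-catalysed alkynylation.
5. Ring order: rings A and B together, then the 15-membered sulfur-containing ring, then its contraction to the 14-membered macrolide.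

**Assumptions**
- The drawn enol (OH on the carbon next to the decalin) is taken as one tautomer of the enolised 1,3-diketone; the diketone delivered by the last step is that compound.
- The silyl ethers of the Roche ester, of (R)-but-3-yn-2-ol and of hydroxyacetone are bought as such (each is also one Me2(t-Bu)SiCl/imidazole step from the parent alcohol); these silyl groups and the isopropylidene group of the methylmalonate building block are protecting groups.
- The (S)-oxazaborolidine-derived catalyst of step 12 is taken to be the enantiomer that shields the enone face required here; its mirror image is equally available.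

**Route**

Step 1
Reactants: 1 methyl (2S)-3-[(tert-butyldimethylsilyl)oxy]-2-methylpropanoate
Product: 3 tert-butyldimethyl{[(2R)-2-methylbut-3-yn-1-yl]oxy}silane, via silyloxy aldehyde 2 (not isolated)
Conditions: i-Bu2AlH, CH2Cl2, −78 °C; then MeOH, dimethyl (1-diazo-2-oxopropyl)phosphonate, K2CO3, −78 °C → rt
Reagents that add atoms: dimethyl (1-diazo-2-oxopropyl)phosphonate, CC(=O)C(=[N+]=[N-])P(=O)(OC)OC
Why: Low-temperature ester-to-aldehyde reduction followed in the same flask by Ohira–Bestmann (Seyferth–Gilbert) homologation; the methyl-bearing stereocentre of the Roche ester is carried over untouched under these mild conditions.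

Step 2
Reactants: 3 tert-butyldimethyl{[(2R)-2-methylbut-3-yn-1-yl]oxy}silane
Product: 4 (2R)-2-methylbut-3-yn-1-ol
Conditions: Bu4NF, THF, 0 °C → rt
Reagents that add atoms: none
Why: Fluoride desilylation frees the primary alcohol now, so that after the coupling only the secondary carbinol is protected and no selective deprotection is needed later.

Step 3
Reactants: 4 (2R)-2-methylbut-3-yn-1-ol; 5 tert-butyl{[(2R)-but-3-yn-2-yl]oxy}dimethylsilane
Product: 6 (2R,7R)-7-[(tert-butyldimethylsilyl)oxy]-2-methylocta-3,5-diyn-1-ol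
Conditions: CuCl (10 mol%), Me2NCH2CH2NMe2 (20 mol%), O2 (1 atm), acetone, rt; 4 added slowly to 5 (4 equiv)
Reagents that add atoms: none
Why: Hay (Glaser-type) oxidative hetero-coupling of two terminal alkynes; the fourfold excess of the cheap alkyne 5 channels 4 into the cross-diyne, whose free OH separates it easily from the bis-silyl homodimer, and neither stereocentre is touched.

Step 4
Reactants: 6 (2R,7R)-7-[(tert-butyldimethylsilyl)oxy]-2-methylocta-3,5-diyn-1-ol
Product: 7 (2R,3Z,5Z,7R)-7-[(tert-butyldimethylsilyl)oxy]-2-methylocta-3,5-dien-1-ol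
Conditions: Zn (activated with Cu(OAc)2, then AgNO3), MeOH/H2O 1:1, 45 °C
Reagents that add atoms: none
Why: Boland reduction: activated zinc delivers hydrogen syn to each triple bond of a conjugated diyne flanked by propargylic oxygen, giving the Z,Z-diene without over-reduction.

Step 5
Reactants: 7 (2R,3Z,5Z,7R)-7-[(tert-butyldimethylsilyl)oxy]-2-methylocta-3,5-dien-1-ol
Product: 9 tert-butyl{[(2R,3Z,5Z,7R,8E)-9-iodo-7-methylnona-3,5,8-trien-2-yl]oxy}dimethylsilane, via dienal 8 (not isolated)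
Conditions: Dess–Martin periodinane, NaHCO3, CH2Cl2, 0 °C; then CrCl2, CHI3, THF/dioxane, 0 °C → rt
Reagents that add atoms: iodoform, IC(I)I
Why: Buffered Dess–Martin oxidation, then Takai olefination of the crude aldehyde (addition of the gem-dichromium reagent and anti elimination give the E-vinyl iodide); the non-basic conditions keep the α-methyl, β,γ-unsaturated aldehyde from epimerising or moving into conjugation.

Step 6
Reactants: 10 1-[(tert-butyldimethylsilyl)oxy]propan-2-one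
Product: 11 2-[(2Z)-4-[(tert-butyldimethylsilyl)oxy]-3-methylbut-2-en-1-yl]-1,3-dioxolane
Conditions: [2-(1,3-dioxolan-2-yl)ethyl]triphenylphosphonium bromide, KN(SiMe3)2, THF, −78 °C; then 10, −78 → 0 °C
Reagents that add atoms: [2-(1,3-dioxolan-2-yl)ethyl]triphenylphosphonium bromide, [Br-].C1COC(CC[P+](c2ccccc2)(c2ccccc2)c2ccccc2)O1
Why: Wittig reaction of an α-silyloxy ketone with a non-stabilised, salt-free ylide, the established Z-selective route to trisubstituted allylic ethers, which places the oxygenated CH2 and the new chain cis (the future ring A alkene geometry).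

Step 7
Reactants: 11 2-[(2Z)-4-[(tert-butyldimethylsilyl)oxy]-3-methylbut-2-en-1-yl]-1,3-dioxolane
Product: 12 (2Z)-4-(1,3-dioxolan-2-yl)-2-methylbut-2-en-1-ol
Conditions: Bu4NF, THF, 0 °C
Reagents that add atoms: none
Why: Fluoride desilylation to the allylic alcohol; the acetal and the alkene geometry are unaffected.

Step 8
Reactants: 12 (2Z)-4-(1,3-dioxolan-2-yl)-2-methylbut-2-en-1-ol
Product: 13 2-[(2Z)-4-bromo-3-methylbut-2-en-1-yl]-1,3-dioxolane
Conditions: CBr4, PPh3, CH2Cl2, −20 → 0 °C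
Reagents that add atoms: carbon tetrabromide, BrC(Br)(Br)Br
Why: Appel bromination, an SN2 displacement at a primary allylic carbon under neutral conditions that keeps the Z-alkene and the acetal.

Step 9
Reactants: 13 2-[(2Z)-4-bromo-3-methylbut-2-en-1-yl]-1,3-dioxolane
Product: 14 2-[(2Z)-3-methylhex-2-en-5-yn-1-yl]-1,3-dioxolane
Conditions: HC≡CMgBr, CuBr·SMe2 (5 mol%), THF, −20 → 0 °C
Reagents that add atoms: ethynylmagnesium bromide, C#C[Mg]Br
Why: Copper-catalysed coupling of an alkynyl Grignard reagent with a primary allylic bromide proceeds at the CH2Br carbon (SN2) and gives the skipped enyne without moving or isomerising the Z-alkene.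

Step 10
Reactants: 14 2-[(2Z)-3-methylhex-2-en-5-yn-1-yl]-1,3-dioxolane; 9 tert-butyl{[(2R,3Z,5Z,7R,8E)-9-iodo-7-methylnona-3,5,8-trien-2-yl]oxy}dimethylsilane
Product: 17 2-[(2Z,5E,7E,9S,10Z,12Z,14R)-14-[(tert-butyldimethylsilyl)oxy]-3,9-dimethylpentadeca-2,5,7,10,12-pentaen-1-yl]-1,3-dioxolane, via alkenylzirconocene 15 (not isolated), via alkenylzinc chloride 16 (not isolated)
Conditions: Cp2Zr(H)Cl, THF, rt; ZnCl2; then 9, Pd(PPh3)4 (5 mol%), THF, rt
Reagents that add atoms: none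
Why: Syn hydrozirconation of the terminal alkyne (Zr at the terminus), transmetalation to zinc and Negishi coupling with retention at both sp2 carbons build the E,E-diene and join the two halves.

Step 11
Reactants: 17 2-[(2Z,5E,7E,9S,10Z,12Z,14R)-14-[(tert-butyldimethylsilyl)oxy]-3,9-dimethylpentadeca-2,5,7,10,12-pentaen-1-yl]-1,3-dioxolane
Product: 19 (3E,6Z,9E,11E,13S,14Z,16Z,18R)-18-[(tert-butyldimethylsilyl)oxy]-1-chloro-7,13-dimethylnonadeca-3,6,9,11,14,16-hexaen-2-one, via pentaenal 18 (not isolated)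
Conditions: Et3SiOTf, 2,4,6-collidine, CH2Cl2, 0 °C; H2O; then Ph3P=CHC(O)CH2Cl, CH2Cl2, rt → 35 °C
Reagents that add atoms: 1-chloro-3-(triphenylphosphoranylidene)propan-2-one, ClCC(=O)C=P(c1ccccc1)(c1ccccc1)c1ccccc1
Why: Base-buffered silyl triflate cleavage of the aldehyde acetal (near neutral, silyl ether kept) and immediate Wittig reaction of the crude skipped aldehyde with the stabilised keto ylide give the E-enone that carries the chloromethyl group needed at the end.

Step 12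
Reactants: 19 (3E,6Z,9E,11E,13S,14Z,16Z,18R)-18-[(tert-butyldimethylsilyl)oxy]-1-chloro-7,13-dimethylnonadeca-3,6,9,11,14,16-hexaen-2-one
Product: 20 1-[(1R,2R,4aR,8aS)-2-[(2R,3Z,5Z,7R)-7-[(tert-butyldimethylsilyl)oxy]octa-3,5-dien-2-yl]-6-methyl-1,2,4a,5,8,8a-hexahydronaphthalen-1-yl]-2-chloroethan-1-one
Conditions: (S)-3,3-diphenyl-1-(2-methylphenyl)tetrahydro-1H,3H-pyrrolo[1,2-c][1,3,2]oxazaborole (20 mol%), AlBr3 (16 mol%), CH2Cl2, −78 → −40 °C
Reagents that add atoms: none
Why: Lewis-acid-catalysed intramolecular Diels–Alder reaction: the E-enone and the E,E-diene react through the endo transition state (acyl cis to the diene substituent, tether trans across the new ring fusion), and the ketone-bound chiral boron cation blocks one enone face and so fixes the absolute sense of all four new centres; the Z,Z-diene cannot reach an s-cis form and stays out.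

Step 13
Reactants: 20 1-[(1R,2R,4aR,8aS)-2-[(2R,3Z,5Z,7R)-7-[(tert-butyldimethylsilyl)oxy]octa-3,5-dien-2-yl]-6-methyl-1,2,4a,5,8,8a-hexahydronaphthalen-1-yl]-2-chloroethan-1-one
Product: 21 2-chloro-1-[(1R,2R,4aR,8aS)-2-[(2R,3Z,5Z,7R)-7-hydroxyocta-3,5-dien-2-yl]-6-methyl-1,2,4a,5,8,8a-hexahydronaphthalen-1-yl]ethan-1-one
Conditions: HF (48% aq.), MeCN, 0 °C
Reagents that add atoms: none
Why: Acidic fluoride desilylation that leaves the base-sensitive chloromethyl ketone alone (no amine present that could be alkylated).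

Step 14
Reactants: 22 2,2,5-trimethyl-1,3-dioxane-4,6-dione
Product: 23 3-{[(9H-fluoren-9-yl)methyl]sulfanyl}-2-methyl-3-oxopropanoic acid
Conditions: (9H-fluoren-9-yl)methanethiol, toluene, 90 °C
Reagents that add atoms: (9H-fluoren-9-yl)methanethiol, SCC1c2ccccc2-c2ccccc12
Why: Thiolysis of the Meldrum's acid ring with loss of acetone, the standard route to malonic half thioesters; the fluorenylmethyl group is a base-labile mask for the thioacid.

Step 15
Reactants: 21 2-chloro-1-[(1R,2R,4aR,8aS)-2-[(2R,3Z,5Z,7R)-7-hydroxyocta-3,5-dien-2-yl]-6-methyl-1,2,4a,5,8,8a-hexahydronaphthalen-1-yl]ethan-1-one; 23 3-{[(9H-fluoren-9-yl)methyl]sulfanyl}-2-methyl-3-oxopropanoic acid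
Product: 24 (2R,3Z,5Z,7R)-7-[(1R,2R,4aR,8aS)-1-(chloroacetyl)-6-methyl-1,2,4a,5,8,8a-hexahydronaphthalen-2-yl]octa-3,5-dien-2-yl 3-{[(9H-fluoren-9-yl)methyl]sulfanyl}-2-methyl-3-oxopropanoate
Conditions: N,N′-dicyclohexylcarbodiimide, CH2Cl2, 0 °C → rt
Reagents that add atoms: none
Why: Carbodiimide esterification of a malonic half acid (through its ketene, so no nucleophilic amine catalyst is needed next to the chloroketone) acylates the carbinol with retention; the malonate carbon is an epimer mixture, which does not matter.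

Step 16
Reactants: 24 (2R,3Z,5Z,7R)-7-[(1R,2R,4aR,8aS)-1-(chloroacetyl)-6-methyl-1,2,4a,5,8,8a-hexahydronaphthalen-2-yl]octa-3,5-dien-2-yl 3-{[(9H-fluoren-9-yl)methyl]sulfanyl}-2-methyl-3-oxopropanoate
Product: 27 target macrolide CNP0360406.2, via thioacid 25 (not isolated), via thiolactone 26 (not isolated)
Conditions: 1,8-diazabicyclo[5.4.0]undec-7-ene (1.1 equiv), NaI (cat.), MeCN (1 mM), 0 °C → rt; then LiBr, i-Pr2NEt, PPh3, 25 → 40 °C
Reagents that add atoms: none
Why: Proposed new method: a macrocyclic alkylative sulfide contraction – the amidine unmasks the thiocarboxylate by E1cB loss of dibenzofulvene, sulfur closes the unstrained 15-membered ring by SN2 on the chloromethyl ketone, and LiBr/amine then enolises the only ketone CH2 (flanked by C=O and S) so that the enolate adds to the neighbouring thioester carbonyl to give a thiirane alkoxide from which Ph3P takes the sulfur, contracting the ring to the 14-membered 1,3-diketone; the methyl group on the malonyl carbon blocks Knoevenagel-type closure to a thiophenone, and that epimerisable centre (between ketone and lactone carbonyl) is expected to settle under the basic conditions to the configuration of the target as the more stable epimer in the rigid macrocycle; the closest known reaction is the Eschenmoser sulfide contraction of acyclic S-(2-oxoalkyl) thioesters to β-diketones, which has not been shown as a ring contraction that forms a macrocycle or on a malonyl thioester.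

**Compound list**
1 | methyl (2S)-3-[(tert-butyldimethylsilyl)oxy]-2-methylpropanoate | COC(=O)[C@@H](C)CO[Si](C)(C)C(C)(C)C | starting material
2 | (2S)-3-[(tert-butyldimethylsilyl)oxy]-2-methylpropanal | O=C[C@@H](C)CO[Si](C)(C)C(C)(C)C | intermediate (not isolated)
3 | tert-butyldimethyl{[(2R)-2-methylbut-3-yn-1-yl]oxy}silane | C#C[C@@H](C)CO[Si](C)(C)C(C)(C)C | intermediate
4 | (2R)-2-methylbut-3-yn-1-ol | C#C[C@@H](C)CO | intermediate
5 | tert-butyl{[(2R)-but-3-yn-2-yl]oxy}dimethylsilane | C#C[C@@H](C)O[Si](C)(C)C(C)(C)C | starting material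
6 | (2R,7R)-7-[(tert-butyldimethylsilyl)oxy]-2-methylocta-3,5-diyn-1-ol | OC[C@H](C)C#CC#C[C@@H](C)O[Si](C)(C)C(C)(C)C | intermediate
7 | (2R,3Z,5Z,7R)-7-[(tert-butyldimethylsilyl)oxy]-2-methylocta-3,5-dien-1-ol | OC[C@H](C)/C=C\C=C/[C@@H](C)O[Si](C)(C)C(C)(C)C | intermediate
8 | (2R,3Z,5Z,7R)-7-[(tert-butyldimethylsilyl)oxy]-2-methylocta-3,5-dienal | O=C[C@H](C)/C=C\C=C/[C@@H](C)O[Si](C)(C)C(C)(C)C | intermediate (not isolated)
9 | tert-butyl{[(2R,3Z,5Z,7R,8E)-9-iodo-7-methylnona-3,5,8-trien-2-yl]oxy}dimethylsilane | I/C=C/[C@H](C)/C=C\C=C/[C@@H](C)O[Si](C)(C)C(C)(C)C | intermediate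
10 | 1-[(tert-butyldimethylsilyl)oxy]propan-2-one | CC(=O)CO[Si](C)(C)C(C)(C)C | starting material
11 | 2-[(2Z)-4-[(tert-butyldimethylsilyl)oxy]-3-methylbut-2-en-1-yl]-1,3-dioxolane | CC(C)(C)[Si](C)(C)OC/C(C)=C\CC1OCCO1 | intermediate
12 | (2Z)-4-(1,3-dioxolan-2-yl)-2-methylbut-2-en-1-ol | OC/C(C)=C\CC1OCCO1 | intermediate
13 | 2-[(2Z)-4-bromo-3-methylbut-2-en-1-yl]-1,3-dioxolane | BrC/C(C)=C\CC1OCCO1 | intermediate
14 | 2-[(2Z)-3-methylhex-2-en-5-yn-1-yl]-1,3-dioxolane | C#CC/C(C)=C\CC1OCCO1 | intermediate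
15 | chlorobis(cyclopentadienyl)[(1E,4Z)-6-(1,3-dioxolan-2-yl)-4-methylhexa-1,4-dien-1-yl]zirconium | Cl[Zr](/C=C/C/C(C)=C\CC1OCCO1)(C1C=CC=C1)C1C=CC=C1 | intermediate (not isolated)
16 | chloro[(1E,4Z)-6-(1,3-dioxolan-2-yl)-4-methylhexa-1,4-dien-1-yl]zinc | Cl[Zn]/C=C/C/C(C)=C\CC1OCCO1 | intermediate (not isolated)
17 | 2-[(2Z,5E,7E,9S,10Z,12Z,14R)-14-[(tert-butyldimethylsilyl)oxy]-3,9-dimethylpentadeca-2,5,7,10,12-pentaen-1-yl]-1,3-dioxolane | O1CCOC1C/C=C(C)\C/C=C/C=C/[C@H](C)/C=C\C=C/[C@@H](C)O[Si](C)(C)C(C)(C)C | intermediate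
18 | (3Z,6E,8E,10S,11Z,13Z,15R)-15-[(tert-butyldimethylsilyl)oxy]-4,10-dimethylhexadeca-3,6,8,11,13-pentaenal | O=CC/C=C(C)\C/C=C/C=C/[C@H](C)/C=C\C=C/[C@@H](C)O[Si](C)(C)C(C)(C)C | intermediate (not isolated)
19 | (3E,6Z,9E,11E,13S,14Z,16Z,18R)-18-[(tert-butyldimethylsilyl)oxy]-1-chloro-7,13-dimethylnonadeca-3,6,9,11,14,16-hexaen-2-one | ClCC(=O)/C=C/C/C=C(C)\C/C=C/C=C/[C@H](C)/C=C\C=C/[C@@H](C)O[Si](C)(C)C(C)(C)C | intermediate
20 | 1-[(1R,2R,4aR,8aS)-2-[(2R,3Z,5Z,7R)-7-[(tert-butyldimethylsilyl)oxy]octa-3,5-dien-2-yl]-6-methyl-1,2,4a,5,8,8a-hexahydronaphthalen-1-yl]-2-chloroethan-1-one | CC1=CC[C@@H]2[C@@H](C(=O)CCl)[C@@H]([C@H](C)/C=C\C=C/[C@@H](C)O[Si](C)(C)C(C)(C)C)C=C[C@H]2C1 | intermediate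
21 | 2-chloro-1-[(1R,2R,4aR,8aS)-2-[(2R,3Z,5Z,7R)-7-hydroxyocta-3,5-dien-2-yl]-6-methyl-1,2,4a,5,8,8a-hexahydronaphthalen-1-yl]ethan-1-one | CC1=CC[C@@H]2[C@@H](C(=O)CCl)[C@@H]([C@H](C)/C=C\C=C/[C@@H](C)O)C=C[C@H]2C1 | intermediate
22 | 2,2,5-trimethyl-1,3-dioxane-4,6-dione (isopropylidene methylmalonate) | CC1C(=O)OC(C)(C)OC1=O | starting material
23 | 3-{[(9H-fluoren-9-yl)methyl]sulfanyl}-2-methyl-3-oxopropanoic acid (racemic) | CC(C(=O)O)C(=O)SCC1c2ccccc2-c2ccccc12 | intermediate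
24 | (2R,3Z,5Z,7R)-7-[(1R,2R,4aR,8aS)-1-(chloroacetyl)-6-methyl-1,2,4a,5,8,8a-hexahydronaphthalen-2-yl]octa-3,5-dien-2-yl 3-{[(9H-fluoren-9-yl)methyl]sulfanyl}-2-methyl-3-oxopropanoate (epimers at the malonate carbon) | CC1=CC[C@@H]2[C@@H](C(=O)CCl)[C@@H]([C@H](C)/C=C\C=C/[C@@H](C)OC(=O)C(C)C(=O)SCC3c4ccccc4-c4ccccc34)C=C[C@H]2C1 | intermediate
25 | (2R,3Z,5Z,7R)-7-[(1R,2R,4aR,8aS)-1-(chloroacetyl)-6-methyl-1,2,4a,5,8,8a-hexahydronaphthalen-2-yl]octa-3,5-dien-2-yl 2-methyl-3-oxo-3-sulfanylpropanoate | CC1=CC[C@@H]2[C@@H](C(=O)CCl)[C@@H]([C@H](C)/C=C\C=C/[C@@H](C)OC(=O)C(C)C(=O)S)C=C[C@H]2C1 | intermediate (not isolated)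
26 | 15-membered thiolactone: the S-(2-oxoethyl) thioester formed when the thioacid sulfur of 25 replaces the chlorine (ring: decalin C1–C(=O)–CH2–S–C(=O)–CH(CH3)–C(=O)–O–CH(CH3)–(Z,Z)-diene–CH(CH3)–decalin C2) | CC1=CC[C@@H]2[C@H]3C(=O)CSC(=O)C(C)C(=O)O[C@H](C)/C=C\C=C/[C@@H](C)[C@H]3C=C[C@H]2C1 | intermediate (not isolated)
27 | target CNP0360406.2: trans-decalin-fused 14-membered lactone with enolised 3,5-diketone, (R)-methyl between ketone and lactone carbonyl, (Z,Z)-diene | CC1=CC[C@@H]2[C@H]3/C(O)=C\C(=O)[C@@H](C)C(=O)O[C@H](C)/C=C\C=C/[C@@H](C)[C@H]3C=C[C@H]2C1 | target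

**Step count**
Total: 16 steps. Longest linear sequence: 11 steps (steps 1, 2, 3, 4, 5, 10, 11, 12, 13, 15, 16).

**Steps most likely to fail, with fallbacks**

Step 16 (new ring contraction). Risks: enolisation at the malonyl carbon instead of the ketone CH2, loss of the thiolate through a ketene, base-induced closure of the product tricarbonyl to a 4-hydroxy-2-pyranone (hence the mild temperature), and an unfavourable epimer ratio at the methyl-bearing carbon. The fallback uses known chemistry, sets out from 18 and returns at 27. Wittig reaction of 18 with (triphenylphosphoranylidene)acetaldehyde gives the trienal F7. Iminium-catalysed intramolecular Diels–Alder reaction ((2S,5S)-5-benzyl-2-tert-butyl-3-methylimidazolidin-4-one, CF3CO2H, MeCN/H2O, 5 °C) gives the decalin aldehyde F8. Vinylogous Mukaiyama aldol reaction with [(2,2-dimethyl-6-methylidene-6H-1,3-dioxin-4-yl)oxy]trimethylsilane and BF3·OEt2 (CH2Cl2, −78 °C) gives the carbinol F9, and Dess–Martin oxidation gives the keto dioxinone F10. Aqueous HF in MeCN frees the secondary alcohol F11. Heating in toluene (110 °C, 0.5 mM) releases the acylketene, which the carbinol traps to give the desmethyl macrolide F12. Dianion formation (LiN(SiMe3)2, 2.1 equiv, THF, −78 °C) and MeI methylate the carbon between ketone and lactone carbonyl under control of the macrocycle to give 27.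

Step 12 (catalytic enantioselective cycloaddition of an α′-chloro trienone). Risks: low face selectivity, ionisation of the dienylic silyl ether by the strong Lewis acid. The fallback uses auxiliary control, sets out from 18 and returns at 20. Masamune–Roush olefination of 18 with diethyl {2-[(4S)-4-benzyl-2-oxo-1,3-oxazolidin-3-yl]-2-oxoethyl}phosphonate (LiCl, i-Pr2NEt, MeCN) gives the trienimide F4. Me2AlCl (1.4 equiv, CH2Cl2, −30 °C) gives the endo adduct, the decalin imide F5, the chelated s-cis imide being attacked on the face away from the benzyl group. MeNHOMe·HCl/AlMe3 gives the Weinreb amide F6 with recovery of the auxiliary, and ClCH2Li (from ICH2Cl and MeLi·LiBr, THF, −78 °C) gives 20.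

Step 11 (skipped aldehyde that can slip into conjugation, and a sluggish chloro ylide). The fallback brings the chlorine in after the cycloaddition, sets out from 18 and returns at 20. Crude 18 is taken at once into a Horner–Wadsworth–Emmons reaction with dimethyl (2-oxopropyl)phosphonate and Ba(OH)2 (wet THF, 0 °C), which is fast and barely basic, to give the methyl trienone F1. The conditions of step 12 give the decalinyl methyl ketone F2. LiN(SiMe3)2/Me3SiCl (THF, −78 °C) forms the kinetic silyl enol ether F3 on the methyl side, and N-chlorosuccinimide converts it into 20.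

Further compounds
F1 | step 11 | (3E,6Z,9E,11E,13S,14Z,16Z,18R)-18-[(tert-butyldimethylsilyl)oxy]-7,13-dimethylnonadeca-3,6,9,11,14,16-hexaen-2-one | CC(=O)/C=C/C/C=C(C)\C/C=C/C=C/[C@H](C)/C=C\C=C/[C@@H](C)O[Si](C)(C)C(C)(C)C
F2 | step 11 | 1-[(1R,2R,4aR,8aS)-2-[(2R,3Z,5Z,7R)-7-[(tert-butyldimethylsilyl)oxy]octa-3,5-dien-2-yl]-6-methyl-1,2,4a,5,8,8a-hexahydronaphthalen-1-yl]ethan-1-one | CC1=CC[C@@H]2[C@@H](C(C)=O)[C@@H]([C@H](C)/C=C\C=C/[C@@H](C)O[Si](C)(C)C(C)(C)C)C=C[C@H]2C1
F3 | step 11 | tert-butyl{[(2R,3Z,5Z,7R)-7-[(1R,2R,4aR,8aS)-6-methyl-1-{1-[(trimethylsilyl)oxy]ethenyl}-1,2,4a,5,8,8a-hexahydronaphthalen-2-yl]octa-3,5-dien-2-yl]oxy}dimethylsilane | CC1=CC[C@@H]2[C@@H](C(=C)O[Si](C)(C)C)[C@@H]([C@H](C)/C=C\C=C/[C@@H](C)O[Si](C)(C)C(C)(C)C)C=C[C@H]2C1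
F4 | step 12 | (4S)-4-benzyl-3-[(2E,5Z,8E,10E,12S,13Z,15Z,17R)-17-[(tert-butyldimethylsilyl)oxy]-6,12-dimethyloctadeca-2,5,8,10,13,15-hexaenoyl]-1,3-oxazolidin-2-one | O=C1OC[C@H](Cc2ccccc2)N1C(=O)/C=C/C/C=C(C)\C/C=C/C=C/[C@H](C)/C=C\C=C/[C@@H](C)O[Si](C)(C)C(C)(C)C
F5 | step 12 | (4S)-4-benzyl-3-{[(1R,2R,4aR,8aS)-2-[(2R,3Z,5Z,7R)-7-[(tert-butyldimethylsilyl)oxy]octa-3,5-dien-2-yl]-6-methyl-1,2,4a,5,8,8a-hexahydronaphthalen-1-yl]carbonyl}-1,3-oxazolidin-2-one | CC1=CC[C@@H]2[C@@H](C(=O)N3[C@@H](Cc4ccccc4)COC3=O)[C@@H]([C@H](C)/C=C\C=C/[C@@H](C)O[Si](C)(C)C(C)(C)C)C=C[C@H]2C1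
F6 | step 12 | (1R,2R,4aR,8aS)-2-[(2R,3Z,5Z,7R)-7-[(tert-butyldimethylsilyl)oxy]octa-3,5-dien-2-yl]-N-methoxy-N,6-dimethyl-1,2,4a,5,8,8a-hexahydronaphthalene-1-carboxamide | CC1=CC[C@@H]2[C@@H](C(=O)N(C)OC)[C@@H]([C@H](C)/C=C\C=C/[C@@H](C)O[Si](C)(C)C(C)(C)C)C=C[C@H]2C1
F7 | step 16 | (2E,5Z,8E,10E,12S,13Z,15Z,17R)-17-[(tert-butyldimethylsilyl)oxy]-6,12-dimethyloctadeca-2,5,8,10,13,15-hexaenal | O=C/C=C/C/C=C(C)\C/C=C/C=C/[C@H](C)/C=C\C=C/[C@@H](C)O[Si](C)(C)C(C)(C)C
F8 | step 16 | (1R,2R,4aR,8aS)-2-[(2R,3Z,5Z,7R)-7-[(tert-butyldimethylsilyl)oxy]octa-3,5-dien-2-yl]-6-methyl-1,2,4a,5,8,8a-hexahydronaphthalene-1-carbaldehyde | CC1=CC[C@@H]2[C@@H](C=O)[C@@H]([C@H](C)/C=C\C=C/[C@@H](C)O[Si](C)(C)C(C)(C)C)C=C[C@H]2C1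
F9 | step 16 | 6-{2-[(1R,2R,4aR,8aS)-2-[(2R,3Z,5Z,7R)-7-[(tert-butyldimethylsilyl)oxy]octa-3,5-dien-2-yl]-6-methyl-1,2,4a,5,8,8a-hexahydronaphthalen-1-yl]-2-hydroxyethyl}-2,2-dimethyl-4H-1,3-dioxin-4-one (carbinol epimers) | CC1=CC[C@@H]2[C@@H](C(O)CC3=CC(=O)OC(C)(C)O3)[C@@H]([C@H](C)/C=C\C=C/[C@@H](C)O[Si](C)(C)C(C)(C)C)C=C[C@H]2C1
F10 | step 16 | 6-{2-[(1R,2R,4aR,8aS)-2-[(2R,3Z,5Z,7R)-7-[(tert-butyldimethylsilyl)oxy]octa-3,5-dien-2-yl]-6-methyl-1,2,4a,5,8,8a-hexahydronaphthalen-1-yl]-2-oxoethyl}-2,2-dimethyl-4H-1,3-dioxin-4-one | CC1=CC[C@@H]2[C@@H](C(=O)CC3=CC(=O)OC(C)(C)O3)[C@@H]([C@H](C)/C=C\C=C/[C@@H](C)O[Si](C)(C)C(C)(C)C)C=C[C@H]2C1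
F11 | step 16 | 6-{2-[(1R,2R,4aR,8aS)-2-[(2R,3Z,5Z,7R)-7-hydroxyocta-3,5-dien-2-yl]-6-methyl-1,2,4a,5,8,8a-hexahydronaphthalen-1-yl]-2-oxoethyl}-2,2-dimethyl-4H-1,3-dioxin-4-one | CC1=CC[C@@H]2[C@@H](C(=O)CC3=CC(=O)OC(C)(C)O3)[C@@H]([C@H](C)/C=C\C=C/[C@@H](C)O)C=C[C@H]2C1
F12 | step 16 | desmethyl macrolide: 27 with CH2 in place of CH(CH3) between ketone and lactone carbonyl (drawn as the triketo form) | CC1=CC[C@@H]2[C@H]3C(=O)CC(=O)CC(=O)O[C@H](C)/C=C\C=C/[C@@H](C)[C@H]3C=C[C@H]2C1
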